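**Retrosynthetic overview**
- The strategy rests on isocoumarin carbons C1–C8a–C8–C7–C6–C5–C4a–C4–C3 being one unbranched chain with oxygen on C1, C8, C6 and C3 (the C4a oxygen is lost as water), running straight on into the diene and C2 of the oxolane. The benzene ring and the pyranone ring are therefore two folds of a linear 1,3-polycarbonyl chain.
- The silyl ether and the C5 chlorine are taken off last. The isocoumarin is then opened at C1–O2 (enol lactone) and C8a–C4a (aldol) to a dienyl triketo-dioxinone, in which the dioxinone masks C1 and C8.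
- The chain is cut at C3–C4 (Claisen acylation) into a dienoyl N-methoxy-N-methylamide (fragment 1) and the trianion of a diketo-dioxinone (fragment 2, from 2,2,6-trimethyl-dioxinone and two acetyl units).
- Fragment 1 comes from vinylogous Horner–Wadsworth–Emmons olefination of an oxolane-2-carbaldehyde, made from 2-deoxy-D-ribose by C-methylation of its furanosyl acetate with AlMe3.
- Ring order: the oxolane (from the sugar) first, then the benzene ring and directly after it the lactone ring, both in one operation.

Key step: step 14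

Remark: atom labels C1 to C8a are isocoumarin numbers; LiN(i-Pr)2 and LiN(SiMe3)2 are taken as commercial solutions; the lactol and its acetate are used as anomer mixtures.

**Route**

Step 1
Reactants: 1 2-deoxy-D-ribose
Product: 2 2-deoxy-D-ribono-1,4-lactone
Conditions: Br2, H2O, rt, dark; evaporation
Reagents that add atoms: none
Why: Bromine-water oxidation of the aldose hemiacetal gives the aldonolactone, which settles as the five-membered 1,4-lactone on concentration, and C3 and C4 of the sugar are not touched.

Step 2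
Reactants: 2 2-deoxy-D-ribono-1,4-lactone
Product: 3 3,5-bis-O-silyl lactone
Conditions: TBSCl, imidazole, DMF, rt
Reagents that add atoms: tert-butyldimethylsilyl chloride, CC(C)(C)[Si](C)(C)Cl
Why: Imidazole-promoted silylation covers the primary and the secondary hydroxyl as tert-butyldimethylsilyl ethers, which tolerate the later bases and Lewis acids.

Step 3
Reactants: 3 3,5-bis-O-silyl lactone
Product: 4 3,5-bis-O-silyl-2-deoxy-D-ribofuranose
Conditions: i-Bu2AlH, CH2Cl2, -78 °C; aq. KNaC4H4O6
Reagents that add atoms: none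
Why: Partial reduction of a lactone with i-Bu2AlH stops at the lactol because the aluminium hemiacetal is stable at -78 °C.

Step 4
Reactants: 4 3,5-bis-O-silyl-2-deoxy-D-ribofuranose
Product: 5 1-O-acetyl-3,5-bis-O-silyl-2-deoxy-D-ribofuranose
Conditions: Ac2O, pyridine, DMAP (cat.), CH2Cl2, 0 °C to rt
Reagents that add atoms: acetic anhydride, CC(=O)OC(C)=O
Why: DMAP-catalysed O-acetylation turns the lactol into an anomeric acetate, a leaving group for Lewis-acid ionisation, and both anomers give the same cation.

Step 5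
Reactants: 5 1-O-acetyl-3,5-bis-O-silyl-2-deoxy-D-ribofuranose; 6 trimethylaluminium
Product: 7 alpha-C-methyl glycoside (bis-silyl ether)
Conditions: AlMe3 (3 equiv), CH2Cl2, -78 to 0 °C
Reagents that add atoms: none
Why: Lewis-acid C-glycosylation of a lactol acetate, in which AlMe3 ionises the acetate and transfers methyl to the furanosyl oxocarbenium ion; the ion reacts through the envelope with a pseudoaxial 3-silyloxy group by inside attack (Woerpel model), so the methyl group should enter cis to the 3-silyloxy group and trans to the C4 side chain (5R in the oxolane).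

Step 6
Reactants: 7 alpha-C-methyl glycoside (bis-silyl ether)
Product: 8 primary alcohol
Conditions: HF·pyridine, pyridine, THF, 0 °C
Reagents that add atoms: none
Why: Selective desilylation, since buffered HF·pyridine cleaves the unhindered primary silyl ether much faster than the secondary one.

Step 7
Reactants: 8 primary alcohol
Product: 9 oxolane-2-carbaldehyde
Conditions: Dess–Martin periodinane, CH2Cl2, 0 °C to rt; used crude
Reagents that add atoms: none
Why: Dess–Martin oxidation runs under near-neutral conditions, so the alpha-alkoxy aldehyde should neither epimerise at C2 nor lose silanol by beta-elimination.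

Step 8
Reactants: 9 oxolane-2-carbaldehyde; 10 triethyl 4-phosphonocrotonate
Product: 11 (E,E)-dienoate ester
Conditions: 10, LiN(SiMe3)2, THF, -78 °C; then 9, -78 to 0 °C
Reagents that add atoms: none
Why: Vinylogous Horner–Wadsworth–Emmons olefination, in which the stabilised phosphonate anion forms the new double bond E and the crotonate brings the second E double bond.

Step 9
Reactants: 11 (E,E)-dienoate ester
Product: 12 (E,E)-dienoyl N-methoxy-N-methylamide (fragment 1)
Conditions: MeNH(OMe)·HCl, i-PrMgCl, THF, -20 to 0 °C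
Reagents that add atoms: N,O-dimethylhydroxylamine hydrochloride, CNOC.Cl
Why: Weinreb amide formation by aminolysis of the ester with the chloromagnesium amide made in the flask, a weak base that should not add to the diene.

Step 10
Reactants: 13 2,2,6-trimethyl-4H-1,3-dioxin-4-one; 14 acetyl chloride
Product: 15 keto-dioxinone
Conditions: 13 (2 equiv), LiN(SiMe3)2 (2 equiv), THF, -78 °C; then 14 (1 equiv); aq. NH4Cl
Reagents that add atoms: none
Why: Gamma-C-acylation of the lithium dienolate of the dioxinone (vinylogous Claisen acylation), with the second equivalent of dienolate taking the proton of the more acidic product.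

Step 11
Reactants: 14 acetyl chloride
Product: 16 N-methoxy-N-methylacetamide
Conditions: MeNH(OMe)·HCl, Et3N, CH2Cl2, 0 °C to rt
Reagents that add atoms: N,O-dimethylhydroxylamine hydrochloride, CNOC.Cl
Why: N-acylation of the amine by the acid chloride gives an acetyl donor that forms a stable chelate on addition and so cannot add twice.

Step 12
Reactants: 15 keto-dioxinone; 16 N-methoxy-N-methylacetamide
Product: 17 diketo-dioxinone methyl ketone (fragment 2)
Conditions: 15, LiN(i-Pr)2 (2.1 equiv), THF, -78 to -40 °C; then 16, -78 to -20 °C; 1 M HCl to pH 4, 0 °C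
Reagents that add atoms: none
Why: Claisen-type acylation of the keto-dioxinone dianion, whose last-formed terminal carbanion (at the methyl group) is the most nucleophilic site, while the tetrahedral N-methoxy-N-methyl chelate releases the diketone only on work-up.

Step 13
Reactants: 17 diketo-dioxinone methyl ketone (fragment 2); 12 (E,E)-dienoyl N-methoxy-N-methylamide (fragment 1)
Product: 18 dienyl triketo-dioxinone
Conditions: 17 (2 equiv) added to LiN(i-Pr)2 (3.1 equiv per 17), THF, -78 to -20 °C; then 12 (1 equiv), -78 to -30 °C; AcOH, -78 °C; crude used at once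
Reagents that add atoms: none
Why: Terminal acylation of a beta-polycarbonyl polyanion (Harris-type Claisen condensation), in which the fully enolised trianion cannot fold on itself, its terminal carbanion adds 1,2 to the amide carbonyl, and the chelated adduct keeps the new ketone masked until the quench.

Step 14
Reactants: 18 dienyl triketo-dioxinone
Product: 20 6,8-dihydroxy-3-dienylisocoumarin silyl ether, via benzodioxinone dienyl ketone 19 (not isolated)
Conditions: Et3N, CH2Cl2, 0 °C to rt; then Cs2CO3, MeCN, 40 °C; aq. NH4Cl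
Reagents that add atoms: none
Why: Et3N forms the dienolate of the dioxinone, whose C5 (future C8a) adds to the ketone that becomes C4a in a 6-(enolexo)-exo-trig aldol, and loss of water with enolisation of the C6 ketone gives the benzene ring irreversibly as benzodioxinone 19; the closest known reaction type is the base-mediated aldol aromatisation of diketo-dioxinones to resorcylate acetonides. Cs2CO3 then enolises the benzylic C3 ketone into conjugation with arene and diene, and the enolate oxygen attacks the acetal-activated C1 carbonyl in a 6-exo-trig acyl substitution that expels acetone and frees the 8-hydroxyl, as in the enol lactonisation of 2-(2-oxoalkyl)benzoates to isocoumarins. No stereocentre is formed, the three oxolane centres lie outside the reacting chain, and both E double bonds stay conjugated throughout. The selectivity needed is the C8a-to-C4a fold and not a C7-to-C3 aldol, an O-cyclisation to a pyranone or a Claisen C-acylation. The dioxinone secures it, because its C5 is the nucleophilic end of the dienolate and its carbonyl is masked until the arene exists, and the dienyl-conjugated C3 ketone is the least electrophilic carbonyl of the chain. The dioxinone acts first as carbon nucleophile and then as acyl donor, so no phenol or carboxyl protecting group is needed.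

Step 15
Reactants: 20 6,8-dihydroxy-3-dienylisocoumarin silyl ether
Product: 21 5-chloro isocoumarin silyl ether
Conditions: NCS (1.0 equiv), MeCN, 0 °C to rt, dark
Reagents that add atoms: N-chlorosuccinimide, O=C1CCC(=O)N1Cl
Why: Electrophilic aromatic chlorination of the resorcinol ring should go to C5, ortho to the free 6-hydroxyl and para to the 8-hydroxyl that is hydrogen-bonded to the lactone carbonyl, as in the chlorination of orsellinates.

Step 16
Reactants: 21 5-chloro isocoumarin silyl ether
Product: 22 target CNP0086741.2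
Conditions: Bu4NF, AcOH, THF, 0 °C to rt
Reagents that add atoms: none
Why: Fluoride-induced cleavage of the secondary silyl ether, with acetic acid as buffer so that the phenols stay protonated and neither the lactone nor the allylic C2–O bond of the oxolane is attacked.

**Compound list**
1 | 2-deoxy-D-ribose | O=CC[C@H](O)[C@H](O)CO | starting material
2 | 2-deoxy-D-ribono-1,4-lactone, (4S,5R)-4-hydroxy-5-(hydroxymethyl)oxolan-2-one | O=C1C[C@H](O)[C@@H](CO)O1 | intermediate
3 | 3,5-bis-O-(tert-butyldimethylsilyl)-2-deoxy-D-ribono-1,4-lactone | O=C1C[C@H](O[Si](C)(C)C(C)(C)C)[C@@H](CO[Si](C)(C)C(C)(C)C)O1 | intermediate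
4 | 3,5-bis-O-(tert-butyldimethylsilyl)-2-deoxy-D-ribofuranose (lactol, anomer mixture) | OC1C[C@H](O[Si](C)(C)C(C)(C)C)[C@@H](CO[Si](C)(C)C(C)(C)C)O1 | intermediate
5 | 1-O-acetyl-3,5-bis-O-(tert-butyldimethylsilyl)-2-deoxy-D-ribofuranose (anomer mixture) | CC(=O)OC1C[C@H](O[Si](C)(C)C(C)(C)C)[C@@H](CO[Si](C)(C)C(C)(C)C)O1 | intermediate
6 | trimethylaluminium, Al(CH3)3 | C[Al](C)C | starting material
7 | (2R,3S,5R)-3-(tert-butyldimethylsilyloxy)-2-[(tert-butyldimethylsilyloxy)methyl]-5-methyloxolane | C[C@@H]1C[C@H](O[Si](C)(C)C(C)(C)C)[C@@H](CO[Si](C)(C)C(C)(C)C)O1 | intermediate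
8 | [(2R,3S,5R)-3-(tert-butyldimethylsilyloxy)-5-methyloxolan-2-yl]methanol | C[C@@H]1C[C@H](O[Si](C)(C)C(C)(C)C)[C@@H](CO)O1 | intermediate
9 | (2S,3S,5R)-3-(tert-butyldimethylsilyloxy)-5-methyloxolane-2-carbaldehyde | C[C@@H]1C[C@H](O[Si](C)(C)C(C)(C)C)[C@@H](C=O)O1 | intermediate
10 | triethyl 4-phosphonocrotonate | CCOC(=O)/C=C/CP(=O)(OCC)OCC | starting material
11 | ethyl (2E,4E)-5-[(2R,3S,5R)-3-(tert-butyldimethylsilyloxy)-5-methyloxolan-2-yl]penta-2,4-dienoate | C[C@@H]1C[C@H](O[Si](C)(C)C(C)(C)C)[C@@H](/C=C/C=C/C(=O)OCC)O1 | intermediate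
12 | (2E,4E)-5-[(2R,3S,5R)-3-(tert-butyldimethylsilyloxy)-5-methyloxolan-2-yl]-N-methoxy-N-methylpenta-2,4-dienamide (fragment 1) | C[C@@H]1C[C@H](O[Si](C)(C)C(C)(C)C)[C@@H](/C=C/C=C/C(=O)N(C)OC)O1 | intermediate
13 | 2,2,6-trimethyl-4H-1,3-dioxin-4-one | CC1=CC(=O)OC(C)(C)O1 | starting material
14 | acetyl chloride | CC(Cl)=O | starting material
15 | 2,2-dimethyl-6-(2-oxopropyl)-4H-1,3-dioxin-4-one | CC(=O)CC1=CC(=O)OC(C)(C)O1 | intermediate
16 | N-methoxy-N-methylacetamide | CC(=O)N(C)OC | intermediate
17 | 1-(2,2-dimethyl-4-oxo-4H-1,3-dioxin-6-yl)pentane-2,4-dione (fragment 2) | CC(=O)CC(=O)CC1=CC(=O)OC(C)(C)O1 | intermediate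
18 | (7E,9E)-1-(2,2-dimethyl-4-oxo-4H-1,3-dioxin-6-yl)-10-[(2R,3S,5R)-3-(tert-butyldimethylsilyloxy)-5-methyloxolan-2-yl]deca-7,9-diene-2,4,6-trione | C[C@@H]1C[C@H](O[Si](C)(C)C(C)(C)C)[C@@H](/C=C/C=C/C(=O)CC(=O)CC(=O)CC2=CC(=O)OC(C)(C)O2)O1 | intermediate
19 | 7-hydroxy-2,2-dimethyl-5-[(3E,5E)-2-oxo-6-[(2R,3S,5R)-3-(tert-butyldimethylsilyloxy)-5-methyloxolan-2-yl]hexa-3,5-dien-1-yl]-4H-1,3-benzodioxin-4-one | C[C@@H]1C[C@H](O[Si](C)(C)C(C)(C)C)[C@@H](/C=C/C=C/C(=O)Cc2cc(O)cc3OC(C)(C)OC(=O)c23)O1 | intermediate
20 | 6,8-dihydroxy-3-[(1E,3E)-4-[(2R,3S,5R)-3-(tert-butyldimethylsilyloxy)-5-methyloxolan-2-yl]buta-1,3-dien-1-yl]-1H-isochromen-1-one | C[C@@H]1C[C@H](O[Si](C)(C)C(C)(C)C)[C@@H](/C=C/C=C/c2cc3cc(O)cc(O)c3c(=O)o2)O1 | intermediate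
21 | 5-chloro-6,8-dihydroxy-3-[(1E,3E)-4-[(2R,3S,5R)-3-(tert-butyldimethylsilyloxy)-5-methyloxolan-2-yl]buta-1,3-dien-1-yl]-1H-isochromen-1-one | C[C@@H]1C[C@H](O[Si](C)(C)C(C)(C)C)[C@@H](/C=C/C=C/c2cc3c(Cl)c(O)cc(O)c3c(=O)o2)O1 | intermediate
22 | 5-chloro-6,8-dihydroxy-3-[(1E,3E)-4-[(2R,3S,5R)-3-hydroxy-5-methyloxolan-2-yl]buta-1,3-dien-1-yl]-1H-isochromen-1-one (CNP0086741.2) | C[C@@H]1C[C@H](O)[C@@H](/C=C/C=C/c2cc3c(Cl)c(O)cc(O)c3c(=O)o2)O1 | target

**Step count**
Total steps: 16. Longest linear sequence: 13 steps (steps 1 to 9, then 13 to 16); fragment 2 takes 3 steps (10 to 12).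

**Steps most likely to fail**

1. Step 13. The third deprotonation may stay incomplete, the polyanion may act as a base toward amide 12 or add to its diene in conjugate fashion, and partly enolised 17 may close on itself before the chain is extended. The fallback sets out from 17 and 12 and comes back to the route at 20; it closes the arene first and attaches the dienyl ketone afterwards. Et3N in CH2Cl2 should aromatise 17 to 7-hydroxy-2,2,5-trimethyl-4H-1,3-benzodioxin-4-one F1, and TBSCl with imidazole should give its aryl silyl ether F2. LiN(i-Pr)2 in THF at -78 °C deprotonates the 5-methyl group (lateral lithiation of an ortho-toluate), and the anion is acylated by 12 to the benzylic dienyl ketone F3. Cs2CO3 in MeCN should close the enol lactone to the 6-O-silyl isocoumarin F4, and KHF2 in MeOH removes the phenolic silyl group selectively to give 20.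

2. Step 14. The chain may fold the other way (C7 onto the C3 ketone), cyclise through oxygen to a pyranone, or stop before the lactone closes. The fallback sets out from 12 and 17 and comes back at 19, which the Cs2CO3 stage of step 14 takes to 20; it carries C3 through the fold at the alcohol level, so only one aldol is possible. Reduction of 12 with i-Bu2AlH in THF at -78 °C should give the (2E,4E)-dienal F5. The trianion of 17 (LiN(i-Pr)2, THF, -78 °C) adds to F5 to give the hydroxy diketo-dioxinone F6 as carbinol epimers, which do not matter. Et3N in CH2Cl2 aromatises F6 by the established diketo-dioxinone fold to the hydroxyalkyl benzodioxinone F7, and MnO2 in CH2Cl2 oxidises the dienylic alcohol to 19.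

3. Step 15. Chlorine may add to the electron-rich 3-dienyl enol lactone, or enter at C7 or twice. The fallback sets out from 18 and comes back at 21; it chlorinates before the lactone exists. Step 14 is stopped after the Et3N stage and 19 is isolated; there the diene is part of an electron-poor dienone and only one phenol is free. NCS in MeCN at 0 °C should then chlorinate ortho to the 7-hydroxyl and para to the ring oxygen to give the 6-chloro benzodioxinone F8, and Cs2CO3 in MeCN at 40 °C closes the lactone to 21.

**Further compounds**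
F1 | step 13 | 7-hydroxy-2,2,5-trimethyl-4H-1,3-benzodioxin-4-one | Cc1cc(O)cc2OC(C)(C)OC(=O)c12
F2 | step 13 | 7-(tert-butyldimethylsilyloxy)-2,2,5-trimethyl-4H-1,3-benzodioxin-4-one | Cc1cc(O[Si](C)(C)C(C)(C)C)cc2OC(C)(C)OC(=O)c12
F3 | step 13 | 7-(tert-butyldimethylsilyloxy)-2,2-dimethyl-5-[(3E,5E)-2-oxo-6-[(2R,3S,5R)-3-(tert-butyldimethylsilyloxy)-5-methyloxolan-2-yl]hexa-3,5-dien-1-yl]-4H-1,3-benzodioxin-4-one | C[C@@H]1C[C@H](O[Si](C)(C)C(C)(C)C)[C@@H](/C=C/C=C/C(=O)Cc2cc(O[Si](C)(C)C(C)(C)C)cc3OC(C)(C)OC(=O)c23)O1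
F4 | step 13 | 6-(tert-butyldimethylsilyloxy)-8-hydroxy-3-[(1E,3E)-4-[(2R,3S,5R)-3-(tert-butyldimethylsilyloxy)-5-methyloxolan-2-yl]buta-1,3-dien-1-yl]-1H-isochromen-1-one | C[C@@H]1C[C@H](O[Si](C)(C)C(C)(C)C)[C@@H](/C=C/C=C/c2cc3cc(O[Si](C)(C)C(C)(C)C)cc(O)c3c(=O)o2)O1
F5 | step 14 | (2E,4E)-5-[(2R,3S,5R)-3-(tert-butyldimethylsilyloxy)-5-methyloxolan-2-yl]penta-2,4-dienal | C[C@@H]1C[C@H](O[Si](C)(C)C(C)(C)C)[C@@H](/C=C/C=C/C=O)O1
F6 | step 14 | (7E,9E)-1-(2,2-dimethyl-4-oxo-4H-1,3-dioxin-6-yl)-6-hydroxy-10-[(2R,3S,5R)-3-(tert-butyldimethylsilyloxy)-5-methyloxolan-2-yl]deca-7,9-diene-2,4-dione (carbinol epimers) | C[C@@H]1C[C@H](O[Si](C)(C)C(C)(C)C)[C@@H](/C=C/C=C/C(O)CC(=O)CC(=O)CC2=CC(=O)OC(C)(C)O2)O1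
F7 | step 14 | 7-hydroxy-5-[(3E,5E)-2-hydroxy-6-[(2R,3S,5R)-3-(tert-butyldimethylsilyloxy)-5-methyloxolan-2-yl]hexa-3,5-dien-1-yl]-2,2-dimethyl-4H-1,3-benzodioxin-4-one (carbinol epimers) | C[C@@H]1C[C@H](O[Si](C)(C)C(C)(C)C)[C@@H](/C=C/C=C/C(O)Cc2cc(O)cc3OC(C)(C)OC(=O)c23)O1
F8 | step 15 | 6-chloro-7-hydroxy-2,2-dimethyl-5-[(3E,5E)-2-oxo-6-[(2R,3S,5R)-3-(tert-butyldimethylsilyloxy)-5-methyloxolan-2-yl]hexa-3,5-dien-1-yl]-4H-1,3-benzodioxin-4-one | C[C@@H]1C[C@H](O[Si](C)(C)C(C)(C)C)[C@@H](/C=C/C=C/C(=O)Cc2c(Cl)c(O)cc3OC(C)(C)OC(=O)c23)O1
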